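**Retrosynthetic overview**

1. The target is cut into three pieces that are joined in one pot: the fully substituted resorcinol (ring A with its side chain), HC(OEt)3 (the coumarin C4 carbon) and an open-chain (R)-hydroxy diketo ester (C2, C3 and all of ring C).
2. Ring order: ring A is bought as the arene. In the last pot the orthoformate ties the formyl carbon and the side-chain OH into a transient isochromene quinone methide, the keto ester closes ring C (dihydropyranone) by cyclodehydration, and C–C bond formation, opening of the isochromene and lactonisation close ring B (coumarin).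
3. Hydroxy diketo ester ⇒ methyl acetoacetate dianion + methyl (R)-3-hydroxybutanoate (pyranone stereocentre from the chiral pool).
4. Resorcinol ⇒ BBr3 demethylation ⇐ ortho-lithiation/methylation ⇐ threo 3-arylbutan-2-ol.
5. threo Alcohol ⇒ hydroxyl-directed hydrogenation of a 2-aryl allylic alcohol (the carbinol centre from (S)-but-3-yn-2-ol sets the benzylic centre) ⇐ copper-catalysed arylmagnesiation of the alkynol.

Assumption: the SMILES is read literally, i.e. (R) at C2 of the dihydropyranone, (R) at the benzylic carbon and (S) at the carbinol carbon of the side chain; aryl bromide 1 is taken as a stock catalogue building block.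

**Route**

Step 1
Reactants: 1 5-bromo-1,3-dimethoxy-2-methylbenzene; 2 (2S)-but-3-yn-2-ol
Product: 6 (2S)-3-(3,5-dimethoxy-4-methylphenyl)but-3-en-2-ol, via arylmagnesium bromide 3 (not isolated), via bromomagnesium alkoxide 4 (not isolated), via vinylmagnesium chelate 5 (not isolated)
Conditions: 1, Mg, Et2O, reflux; 2, EtMgBr (1.0 equiv), Et2O, 0 °C; combine (Grignard 2.0 equiv), CuI (15 mol%), reflux, 24 h; aq. NH4Cl
Reagents that add atoms: none
Why: Copper-catalysed anti-arylmagnesiation of a propargylic magnesium alkoxide (Duboudin–Jousseaume carbomagnesiation) delivers the aryl group to the internal alkyne carbon through the five-membered chelate 5 and gives the 2-aryl allylic alcohol on protonation; the carbinol centre of 2 is not touched and stays (S).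

Step 2
Reactants: 6 (2S)-3-(3,5-dimethoxy-4-methylphenyl)but-3-en-2-ol
Product: 7 (2S,3R)-3-(3,5-dimethoxy-4-methylphenyl)butan-2-ol
Conditions: H2 (30 bar), [Rh(nbd)(dppb)]BF4 (5 mol%; nbd = norbornadiene, dppb = 1,4-bis(diphenylphosphino)butane), CH2Cl2, 25 °C
Reagents that add atoms: none
Why: Hydroxyl-directed homogeneous hydrogenation (Brown–Evans, cationic monovalent rhodium): the alcohol binds rhodium, the carbinol methyl turns away from the aryl group to avoid allylic 1,2-strain, and H2 is delivered to the alkene face on the side of the bound oxygen, which sets the benzylic centre as (R), i.e. the threo (2S,3R) isomer.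

Step 3
Reactants: 7 (2S,3R)-3-(3,5-dimethoxy-4-methylphenyl)butan-2-ol
Product: 9 (2S,3R)-3-(3,5-dimethoxy-2,4-dimethylphenyl)butan-2-ol, via dilithio species 8 (not isolated)
Conditions: n-BuLi (2.3 equiv), TMEDA, Et2O, 0 → 25 °C; MeI (1.5 equiv), −78 → 0 °C; H2O
Reagents that add atoms: iodomethane, CI
Why: Directed ortho-metalation: the methoxy group and the side-chain lithium alkoxide direct lithiation to the ring position between them (the two free positions are equivalent), and aryllithium 8 is C-methylated by MeI much faster than the lithium alkoxide is O-methylated; no stereocentre is involved.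

Step 4
Reactants: 9 (2S,3R)-3-(3,5-dimethoxy-2,4-dimethylphenyl)butan-2-ol
Product: 10 5-[(2R,3S)-3-hydroxybutan-2-yl]-2,4-dimethylbenzene-1,3-diol
Conditions: BBr3 (4 equiv), CH2Cl2, −78 → 0 °C; H2O
Reagents that add atoms: none
Why: Aryl methyl ether cleavage by BBr3 (O–B complexation, then bromide attack at methyl); at low temperature the side-chain alcohol is only held as a borate and returns on hydrolysis, so neither stereocentre is touched.

Step 5
Reactants: 11 methyl acetoacetate; 12 methyl (3R)-3-hydroxybutanoate
Product: 14 methyl (7R)-7-hydroxy-3,5-dioxooctanoate, via dilithium dienolate 13 (not isolated)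
Conditions: 11 (3 equiv), LiN(i-Pr)2 (6 equiv), THF, −78 → 0 °C; 12 (1 equiv), −40 → 0 °C; AcOH, −78 °C
Reagents that add atoms: none
Why: γ-Acylation of the acetoacetate dianion by an ester (Claisen condensation of the Huckin–Weiler dianion): one equivalent of 13 deprotonates the hydroxyl, the second attacks the ester carbonyl and the third deprotonates the diketo ester formed, which protects it from over-addition; the C–O stereocentre of 12 is not involved and stays (R).

Step 6
Reactants: 10 5-[(2R,3S)-3-hydroxybutan-2-yl]-2,4-dimethylbenzene-1,3-diol; 14 methyl (7R)-7-hydroxy-3,5-dioxooctanoate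
Product: 18 7-hydroxy-5-[(2R,3S)-3-hydroxybutan-2-yl]-6,8-dimethyl-3-[(2R)-2-methyl-4-oxo-3,4-dihydro-2H-pyran-6-yl]-2H-chromen-2-one, via quinone methide 15 (not isolated), via dihydropyranone ester 16 (not isolated), via benzylidene ester 17 (not isolated)
Conditions: 10, HC(OEt)3 (1.1 equiv), TFA (10 equiv), ClCH2CH2Cl, 0 → 25 °C, 30 min; then 14 (1.2 equiv), 25 → 45 °C; aq. NaHCO3
Reagents that add atoms: triethyl orthoformate, CCOC(OCC)OCC
Why: Proposed new method: TFA and HC(OEt)3 formylate the single free ring position of 10 and the side-chain hydroxyl closes on the new carbon to give quinone methide 15 (the orthoformate ring closure used to finish citrinin-type isochromenes); in the same acid 14 cyclodehydrates to 16 (ring C; the carbinol C–O bond is untouched, so (R) is kept), the enol of the vinylogous β-keto ester 16 adds to C1 of protonated 15, re-ionisation of the benzylic C–O bond and loss of the α-proton give 17, and the ortho-phenol lactonises on the methyl ester (ring B), which frees the side-chain alcohol again; the closest known reaction types are the addition of 1,3-dicarbonyl compounds to citrinin-type quinone methides and the Knoevenagel–lactonisation synthesis of 3-substituted coumarins from salicylaldehydes.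

**Compound list**

1 | 5-bromo-1,3-dimethoxy-2-methylbenzene | COc1cc(Br)cc(OC)c1C | starting material
2 | (2S)-but-3-yn-2-ol | C[C@H](O)C#C | starting material
3 | (3,5-dimethoxy-4-methylphenyl)magnesium bromide | COc1cc([Mg]Br)cc(OC)c1C | intermediate
4 | bromomagnesium (2S)-but-3-yn-2-olate | C#C[C@H](C)O[Mg]Br | intermediate
5 | (5S)-4-(3,5-dimethoxy-4-methylphenyl)-5-methyl-2,5-dihydro-1,2-oxamagnesole (cyclic vinylmagnesium alkoxide) | C[C@@H]1O[Mg]C=C1c1cc(OC)c(C)c(OC)c1 | intermediate
6 | (2S)-3-(3,5-dimethoxy-4-methylphenyl)but-3-en-2-ol | C[C@H](O)C(=C)c1cc(OC)c(C)c(OC)c1 | intermediate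
7 | (2S,3R)-3-(3,5-dimethoxy-4-methylphenyl)butan-2-ol | COc1cc(cc(OC)c1C)[C@@H](C)[C@H](C)O | intermediate
8 | lithium (2S,3R)-3-(2-lithio-3,5-dimethoxy-4-methylphenyl)butan-2-olate | [Li]c1c(OC)c(C)c(OC)cc1[C@@H](C)[C@H](C)O[Li] | intermediate
9 | (2S,3R)-3-(3,5-dimethoxy-2,4-dimethylphenyl)butan-2-ol | COc1cc([C@@H](C)[C@H](C)O)c(C)c(OC)c1C | intermediate
10 | 5-[(2R,3S)-3-hydroxybutan-2-yl]-2,4-dimethylbenzene-1,3-diol | Cc1c(O)cc([C@@H](C)[C@H](C)O)c(C)c1O | intermediate
11 | methyl acetoacetate (methyl 3-oxobutanoate) | COC(=O)CC(C)=O | starting material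
12 | methyl (3R)-3-hydroxybutanoate | C[C@@H](O)CC(=O)OC | starting material
13 | dilithium dienolate (2,4-dianion) of methyl 3-oxobutanoate | [Li+].[Li+].COC([O-])=CC(=C)[O-] | intermediate
14 | methyl (7R)-7-hydroxy-3,5-dioxooctanoate | COC(=O)CC(=O)CC(=O)C[C@@H](C)O | intermediate
15 | (3S,4R)-6-hydroxy-3,4,5,7-tetramethyl-3,4-dihydro-8H-isochromen-8-one (quinone methide) | C[C@H]1[C@@H](OC=C2C1=C(C)C(O)=C(C)C2=O)C | intermediate
16 | methyl 2-[(2R)-2-methyl-4-oxo-3,4-dihydro-2H-pyran-6-yl]acetate | COC(=O)CC1=CC(=O)C[C@@H](C)O1 | intermediate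
17 | methyl (2Z)-3-{2,4-dihydroxy-6-[(2R,3S)-3-hydroxybutan-2-yl]-3,5-dimethylphenyl}-2-[(2R)-2-methyl-4-oxo-3,4-dihydro-2H-pyran-6-yl]prop-2-enoate | COC(=O)/C(=C\c1c(O)c(C)c(O)c(C)c1[C@@H](C)[C@H](C)O)C1=CC(=O)C[C@@H](C)O1 | intermediate
18 | 7-hydroxy-5-[(2R,3S)-3-hydroxybutan-2-yl]-6,8-dimethyl-3-[(2R)-2-methyl-4-oxo-3,4-dihydro-2H-pyran-6-yl]-2H-chromen-2-one | Cc1c(O)c(C)c2oc(=O)c(C3=CC(=O)C[C@@H](C)O3)cc2c1[C@@H](C)[C@H](C)O | target

**Step count and risks**

Total step count: 6. Longest linear sequence: 5 (steps 1, 2, 3, 4, 6); step 5 is the one-step side branch.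

The three steps most likely to fail are step 6, step 3 and step 5.

Step 6 is an untested three-component cascade. The enol of 16 is a weak nucleophile, its ring C5 position can compete, and hot acid could erode the pyranone stereocentre. If it fails, the roles of the partners are reversed. The fallback sets out from 14 and 10. Ester 14 is cyclodehydrated alone (TFA, CH2Cl2, 25 °C) and 16 is isolated. Its activated methylene is formylated (NaH, HCO2Me, THF, 0 °C) to methyl (2Z)-3-hydroxy-2-[(2R)-2-methyl-4-oxo-3,4-dihydro-2H-pyran-6-yl]prop-2-enoate F1. F1 is then condensed with resorcinol 10 in a Pechmann-type reaction (MeSO3H or TFA, 25–40 °C). Here the arene is the nucleophile: its single free position attacks the formyl carbon, dehydration gives 17 and lactonisation follows. The fallback comes back to the route at 18.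

Step 3 requires lithiation at a ring position flanked by a methoxy group and the branched side chain, which may be slow or may give lateral lithiation of the ring methyl. The fallback sets out from 7 and uses electrophilic substitution and cross-coupling in place of metalation. NBS (1.05 equiv, MeCN, 0 °C) brominates one of the two equivalent positions ortho/para to the methoxy groups to give (2S,3R)-3-(2-bromo-3,5-dimethoxy-4-methylphenyl)butan-2-ol F2. Suzuki methylation (trimethylboroxine, Pd(OAc)2/SPhos, K3PO4, dioxane/H2O, 100 °C) then gives 9, where the fallback rejoins the route.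

Step 5 acylates the dianion with an unprotected β-hydroxy ester, whose alkoxide is a poor electrophile, so conversion may be low. The fallback sets out from 12 and replaces the dianion by a masked acylketene. Ester 12 is converted (MeNH(OMe)·HCl, i-PrMgCl, THF, −20 °C) into (3R)-3-hydroxy-N-methoxy-N-methylbutanamide F3. The lithium dienolate of 2,2,6-trimethyl-4H-1,3-dioxin-4-one F4 (from the dioxinone and LiN(i-Pr)2, THF, −78 °C, 3 equiv) is acylated by F3 to give 6-[(4R)-4-hydroxy-2-oxopentyl]-2,2-dimethyl-4H-1,3-dioxin-4-one F5. Heating F5 in toluene/MeOH (110 °C) releases the acylketene, which methanol traps to give 14, where the fallback rejoins the route.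

**Further compounds**

F1 | step 6 | methyl (2Z)-3-hydroxy-2-[(2R)-2-methyl-4-oxo-3,4-dihydro-2H-pyran-6-yl]prop-2-enoate | COC(=O)/C(=C\O)C1=CC(=O)C[C@@H](C)O1
F2 | step 3 | (2S,3R)-3-(2-bromo-3,5-dimethoxy-4-methylphenyl)butan-2-ol | COc1cc([C@@H](C)[C@H](C)O)c(Br)c(OC)c1C
F3 | step 5 | (3R)-3-hydroxy-N-methoxy-N-methylbutanamide | C[C@@H](O)CC(=O)N(C)OC
F4 | step 5 | lithium dienolate of 2,2,6-trimethyl-4H-1,3-dioxin-4-one | [Li+].C=C1C=C([O-])OC(C)(C)O1
F5 | step 5 | 6-[(4R)-4-hydroxy-2-oxopentyl]-2,2-dimethyl-4H-1,3-dioxin-4-one | C[C@@H](O)CC(=O)CC1=CC(=O)OC(C)(C)O1
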